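**Retrosynthetic overview**

1. The target is a dimer of one (2R,3R)-7,8,3',4'-oxygenated flavan. The upper unit is all-cis (2R,3R,4R) and carries at C4 the C6 carbon of the lower (2R,3R,4S)-flavan-3,4-diol. The C4–C6 interflavan bond is cut to a flavan-4-one (electrophile) and a 6-metallated flavan (nucleophile), both taken from one monomer.
2. The all-cis upper unit is the syn-hydrogenation product of a C3=C4 silyl enol ether, hydrogen entering opposite the C2 aryl group. The 3,4-trans diol of the lower unit comes from DDQ oxidation at C4 of the 2,3-cis flavan.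
3. Ring C of the monomer is cut at O1–C8a and C3–C4. The enabling feature: O1 sits on C8a of ring A, and C8a is ortho (through C4a) to the benzylic carbon C4. Ring A with C4 is therefore a 2-bromobenzyl bromide (1,3-dielectrophile C8a/C4), and O1–C2–C3 with ring B on C2 is the enolate of an aryl methyl ketone (1,3-O,C-dinucleophile).
4. Ring order: rings A and B are bought as benzenoid pieces; ring C is closed once, in the key step, and its product serves both halves; C2 and C3 are then set by asymmetric hydroboration; the two heterocycles are joined last.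

Key step: step 5

Remark: the face selectivity of the borane in step 6 is assigned by analogy with 1-arylcycloalkenes; should the opposite face be attacked, the reagent from (−)-α-pinene is used instead and nothing else changes.

**Route**

Step 1
Reactants: 1 2-bromo-3-hydroxy-4-methoxybenzaldehyde
Product: 2 2-bromo-3,4-dihydroxybenzaldehyde
Conditions: BBr3 (2.5 equiv), CH2Cl2, −78 → 20 °C; then H2O
Reagents that add atoms: none
Why: Lewis-acid cleavage of the aryl methyl ether (BBr3 demethylation) should free the second phenol so that both ring A oxygens can carry hydrogenolysable benzyl groups; aldehyde and aryl bromide are inert.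

Step 2
Reactants: 2 2-bromo-3,4-dihydroxybenzaldehyde
Product: 3 3,4-bis(benzyloxy)-2-bromobenzaldehyde
Conditions: BnBr (2.3 equiv), K2CO3, DMF, 60 °C
Reagents that add atoms: benzyl bromide, BrCc1ccccc1
Why: Williamson etherification of both phenols should proceed cleanly; no stereocentre is involved.

Step 3
Reactants: 3 3,4-bis(benzyloxy)-2-bromobenzaldehyde
Product: 4 [3,4-bis(benzyloxy)-2-bromophenyl]methanol
Conditions: NaBH4, THF/MeOH, 0 °C
Reagents that add atoms: none
Why: Borohydride reduction of the aldehyde should give the benzylic alcohol without touching the aryl bromide or the benzyl ethers.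

Step 4
Reactants: 4 [3,4-bis(benzyloxy)-2-bromophenyl]methanol
Product: 5 1,2-bis(benzyloxy)-3-bromo-4-(bromomethyl)benzene
Conditions: PBr3 (0.4 equiv), CH2Cl2, 0 °C
Reagents that add atoms: phosphorus tribromide, BrP(Br)Br
Why: Bromination of the benzylic alcohol through its phosphite ester (SN2) should give the 1,3-dielectrophile, with the benzylic C–Br as the future C4 and the aryl C–Br as the future C8a.

Step 5
Reactants: 5 1,2-bis(benzyloxy)-3-bromo-4-(bromomethyl)benzene, 6 1-[3,4-bis(benzyloxy)phenyl]ethan-1-one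
Product: 8 7,8-bis(benzyloxy)-2-[3,4-bis(benzyloxy)phenyl]-4H-chromene, via C-benzylated ketone 7 (not isolated)
Conditions: 6 (1.5 equiv), KOtBu (2.6 equiv), CuI (10 mol %), 1,10-phenanthroline (20 mol %), 1,4-dioxane, slow addition of 5 at 20 °C, then 100 °C
Reagents that add atoms: none
Why: Proposed new method: the potassium enolate of 6 should be C-benzylated by the benzylic bromide of 5 (SN2, the aryl bromide being inert at 20 °C) to give 7, whose (Z)-enolate, formed by the second equivalent of base, holds the enolate oxygen cis to the CH2Ar chain and should close ring C at 100 °C by copper-catalysed Ullmann-type C(aryl)–O coupling (oxidative addition of the C8a–Br bond to the monovalent copper enolate, then reductive elimination from trivalent copper). The closest known reactions are the CuI-catalysed domino C-benzylation/O-arylation of 1,3-dicarbonyl compounds with 2-bromobenzyl bromides to 4H-chromenes and the separate copper-catalysed intramolecular O-arylation of aryl ketone enolates; the extension proposed here is to a non-activated aryl methyl ketone in one flask. Ring C closes as a six-membered ring by attack of O1 on C8a, with the C2=C3 enol double bond ending up inside the ring, whereas C-arylation would need a four-membered ring and cannot compete. No stereocentre is formed (8 is achiral), which is intended, since C2 and C3 are set together in step 6. The step needs mono- over bis-benzylation and C- over O-alkylation, which slow addition of 5 to an excess of the soft potassium enolate should secure, and it needs site selectivity between the two C–Br bonds, which their different mechanisms (SN2 at 20 °C, copper catalysis at 100 °C) should secure; the aryl bromide has no ortho hydrogen, so aryne formation is excluded.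

Step 6
Reactants: 8 7,8-bis(benzyloxy)-2-[3,4-bis(benzyloxy)phenyl]-4H-chromene
Product: 9 (2R,3S)-7,8-bis(benzyloxy)-2-[3,4-bis(benzyloxy)phenyl]chroman-3-ol (2,3-trans)
Conditions: IpcBH2 (monoisopinocampheylborane from (+)-α-pinene), THF, −25 °C; then NaOH, H2O2, 0 → 20 °C
Reagents that add atoms: hydrogen peroxide, OO
Why: Asymmetric hydroboration–oxidation of the trisubstituted enol ether should place boron on C3 (β to O1 and remote from the aryl group) and hydrogen on C2 from the same face, which gives the 2,3-trans alcohol after oxidation with retention; the isopinocampheyl group selects the face, as with 1-arylcycloalkenes, and so sets C2 as R and C3 as S.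

Step 7
Reactants: 9 (2R,3S)-7,8-bis(benzyloxy)-2-[3,4-bis(benzyloxy)phenyl]chroman-3-ol
Product: 10 (2R)-7,8-bis(benzyloxy)-2-[3,4-bis(benzyloxy)phenyl]chroman-3-one
Conditions: Dess–Martin periodinane, NaHCO3, CH2Cl2, 0 → 20 °C
Reagents that add atoms: none
Why: Dess–Martin oxidation under buffered neutral conditions should give the flavan-3-one without enolisation, so that C2 keeps its configuration.

Step 8
Reactants: 10 (2R)-7,8-bis(benzyloxy)-2-[3,4-bis(benzyloxy)phenyl]chroman-3-one
Product: 11 (2R,3R)-7,8-bis(benzyloxy)-2-[3,4-bis(benzyloxy)phenyl]chroman-3-ol (2,3-cis)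
Conditions: Li[HB(s-Bu)3] (L-Selectride), THF, −78 °C; then H2O
Reagents that add atoms: none
Why: Reduction with a bulky hydride should occur by equatorial attack and give the axial 3-OH cis to the equatorial C2 aryl group (C3 R), the known way to invert C3 of 2,3-trans flavan-3-ols; C2 is not touched at −78 °C.

Step 9
Reactants: 11 (2R,3R)-7,8-bis(benzyloxy)-2-[3,4-bis(benzyloxy)phenyl]chroman-3-ol
Product: 12 (2R,3R)-7,8-bis(benzyloxy)-2-[3,4-bis(benzyloxy)phenyl]-3-(tert-butyldimethylsilyloxy)chroman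
Conditions: TBSOTf, 2,6-lutidine, CH2Cl2, −78 → 0 °C
Reagents that add atoms: tert-butyldimethylsilyl trifluoromethanesulfonate, CC(C)(C)[Si](C)(C)OS(=O)(=O)C(F)(F)F
Why: Silylation of the hindered axial secondary alcohol with the silyl triflate should be complete; no stereocentre is touched.

Step 10
Reactants: 12 (2R,3R)-7,8-bis(benzyloxy)-2-[3,4-bis(benzyloxy)phenyl]-3-(tert-butyldimethylsilyloxy)chroman
Product: 13 (2R,3R,4S)-7,8-bis(benzyloxy)-2-[3,4-bis(benzyloxy)phenyl]-3-(tert-butyldimethylsilyloxy)chroman-4-ol (2,3-cis-3,4-trans)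
Conditions: DDQ (1.2 equiv), CH2Cl2/H2O (18:1), 0 → 20 °C
Reagents that add atoms: water, O
Why: DDQ-mediated benzylic oxidation should abstract hydride from C4 to give the cation stabilised by O1 and the C7 benzyloxy group, and water should add on the face opposite the axial 3-silyloxy group, which sets C4 as S (3,4-trans).

Step 11
Reactants: 13 (2R,3R,4S)-7,8-bis(benzyloxy)-2-[3,4-bis(benzyloxy)phenyl]-3-(tert-butyldimethylsilyloxy)chroman-4-ol (one portion)
Product: 14 (2R,3S)-7,8-bis(benzyloxy)-2-[3,4-bis(benzyloxy)phenyl]-3-(tert-butyldimethylsilyloxy)chroman-4-one (2,3-cis)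
Conditions: Dess–Martin periodinane, NaHCO3, CH2Cl2, 0 → 20 °C
Reagents that add atoms: none
Why: Dess–Martin oxidation of the benzylic alcohol should give the flavan-4-one that serves as the upper unit electrophile; C2 is untouched and the configuration at C3 has no consequence later.

Step 12
Reactants: 13 (2R,3R,4S)-7,8-bis(benzyloxy)-2-[3,4-bis(benzyloxy)phenyl]-3-(tert-butyldimethylsilyloxy)chroman-4-ol (other portion)
Product: 15 (2R,3S,4S)-7,8-bis(benzyloxy)-2-[3,4-bis(benzyloxy)phenyl]-3,4-bis(tert-butyldimethylsilyloxy)chroman (2α-aryl, 3α-O, 4β-O)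
Conditions: TBSOTf, 2,6-lutidine, CH2Cl2, −78 °C
Reagents that add atoms: tert-butyldimethylsilyl trifluoromethanesulfonate, CC(C)(C)[Si](C)(C)OS(=O)(=O)C(F)(F)F
Why: Silylation of the benzylic alcohol at low temperature with a hindered base should protect C4–O as a silyl ether, which resists organolithium reagents and hydrogenolysis; no stereocentre is touched.

Step 13
Reactants: 15 (2R,3S,4S)-7,8-bis(benzyloxy)-2-[3,4-bis(benzyloxy)phenyl]-3,4-bis(tert-butyldimethylsilyloxy)chroman
Product: 16 (2R,3S,4S)-7,8-bis(benzyloxy)-2-[3,4-bis(benzyloxy)phenyl]-6-bromo-3,4-bis(tert-butyldimethylsilyloxy)chroman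
Conditions: NBS (1.05 equiv), CH2Cl2, −40 → 0 °C, dark
Reagents that add atoms: N-bromosuccinimide, O=C1CCC(=O)N1Br
Why: Electrophilic aromatic bromination should occur at C6, which is ortho to the C7 benzyloxy group and para to O1, whereas C5 is shielded by the C4 silyloxy group and ring B is less electron-rich.

Step 14
Reactants: 16 (2R,3S,4S)-7,8-bis(benzyloxy)-2-[3,4-bis(benzyloxy)phenyl]-6-bromo-3,4-bis(tert-butyldimethylsilyloxy)chroman, 14 (2R,3S)-7,8-bis(benzyloxy)-2-[3,4-bis(benzyloxy)phenyl]-3-(tert-butyldimethylsilyloxy)chroman-4-one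
Product: 20 (2R)-7,8-bis(benzyloxy)-2-[3,4-bis(benzyloxy)phenyl]-3-(tert-butyldimethylsilyloxy)-4-[(2R,3S,4S)-7,8-bis(benzyloxy)-2-[3,4-bis(benzyloxy)phenyl]-3,4-bis(tert-butyldimethylsilyloxy)chroman-6-yl]-2H-chromene, via aryllithium 17 (not isolated), via arylcerium dichloride 18 (not isolated), via tertiary carbinol 19 (not isolated)
Conditions: 16, t-BuLi (2.05 equiv), THF, −78 °C; CeCl3 (anhydrous), −78 °C; then 14, −78 → −40 °C; then Et3N, MsCl, −40 → 0 °C
Reagents that add atoms: none
Why: Halogen–lithium exchange, transmetalation to the weakly basic organocerium reagent (which should suppress enolisation and ring opening of the flavanone), 1,2-addition to the C4 ketone and dehydration through the tertiary mesylate (E1) follow the classical aryl-metal addition/dehydration route to 4-arylflav-3-enes; the carbinol centre and C3 become sp2 and C2 is untouched.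

Step 15
Reactants: 20 the 3-silyloxy-4-aryl-2H-chromene dimer
Product: 21 all-cis protected dimer: 7,8-bis(benzyloxy)-2α-[3,4-bis(benzyloxy)phenyl]-3α-(tert-butyldimethylsilyloxy)-4α-[(2R,3S,4S)-7,8-bis(benzyloxy)-2-[3,4-bis(benzyloxy)phenyl]-3,4-bis(tert-butyldimethylsilyloxy)chroman-6-yl]chroman (upper unit 2R, hydrogens at C3 and C4 both β)
Conditions: H2 (5 bar), Pd/C (10 %), pyridine (0.5 equiv), EtOAc, 25 °C
Reagents that add atoms: none
Why: Heterogeneous syn hydrogenation of the tetrasubstituted silyl enol ether should deliver both hydrogens to the face opposite the pseudo-axial C2 aryl group, so that the 3-silyloxy and 4-aryl groups end up cis to the C2 aryl group (all-cis), as known for 3,4-disubstituted 2H-chromenes and 4-arylflav-3-enes; pyridine-poisoned Pd/C should leave the benzyl ethers in place.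

Step 16
Reactants: 21 the all-cis protected dimer
Product: 22 octaphenol tris(silyl ether): the dimer with eight free phenols and tert-butyldimethylsilyl ethers at C3 of the upper unit and at C3 and C4 of the lower unit
Conditions: H2 (1 bar), Pd(OH)2/C, THF/EtOAc, 25 °C
Reagents that add atoms: none
Why: Hydrogenolysis of the eight aryl benzyl ethers should proceed under neutral aprotic conditions, while the three silyl ethers (including the benzylic one at C4 of the lower unit) and the ring C–O bonds are retained.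

Step 17
Reactants: 22 the octaphenol tris(silyl ether)
Product: 23 the target, (2R,3R,4R)-2-(3,4-dihydroxyphenyl)-4-[(2R,3R,4S)-2-(3,4-dihydroxyphenyl)-3,4,7,8-tetrahydroxychroman-6-yl]chroman-3,7,8-triol
Conditions: HF·pyridine, pyridine/THF, 0 → 20 °C, argon
Reagents that add atoms: none
Why: Fluoride-mediated desilylation in a pyridine-buffered medium should free the three aliphatic hydroxyl groups without ionising the benzylic C4–OH of the lower unit; no stereocentre is touched.

**Compound list**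

1 | 2-bromo-3-hydroxy-4-methoxybenzaldehyde | O=Cc1ccc(OC)c(O)c1Br | starting material
2 | 2-bromo-3,4-dihydroxybenzaldehyde | O=Cc1ccc(O)c(O)c1Br | intermediate
3 | 3,4-bis(benzyloxy)-2-bromobenzaldehyde | O=Cc1ccc(OCc2ccccc2)c(OCc2ccccc2)c1Br | intermediate
4 | [3,4-bis(benzyloxy)-2-bromophenyl]methanol | OCc1ccc(OCc2ccccc2)c(OCc2ccccc2)c1Br | intermediate
5 | 1,2-bis(benzyloxy)-3-bromo-4-(bromomethyl)benzene | BrCc1ccc(OCc2ccccc2)c(OCc2ccccc2)c1Br | intermediate
6 | 1-[3,4-bis(benzyloxy)phenyl]ethan-1-one | CC(=O)c1ccc(OCc2ccccc2)c(OCc2ccccc2)c1 | starting material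
7 | 3-[3,4-bis(benzyloxy)-2-bromophenyl]-1-[3,4-bis(benzyloxy)phenyl]propan-1-one (formed in the flask) | O=C(CCc1ccc(OCc2ccccc2)c(OCc2ccccc2)c1Br)c1ccc(OCc2ccccc2)c(OCc2ccccc2)c1 | intermediate
8 | 7,8-bis(benzyloxy)-2-[3,4-bis(benzyloxy)phenyl]-4H-chromene (achiral) | C1=C(c2ccc(OCc3ccccc3)c(OCc3ccccc3)c2)Oc2c(C1)ccc(OCc1ccccc1)c2OCc1ccccc1 | intermediate
9 | (2R,3S)-7,8-bis(benzyloxy)-2-[3,4-bis(benzyloxy)phenyl]chroman-3-ol (2,3-trans) | O[C@H]1Cc2ccc(OCc3ccccc3)c(OCc3ccccc3)c2O[C@@H]1c1ccc(OCc2ccccc2)c(OCc2ccccc2)c1 | intermediate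
10 | (2R)-7,8-bis(benzyloxy)-2-[3,4-bis(benzyloxy)phenyl]chroman-3-one | O=C1Cc2ccc(OCc3ccccc3)c(OCc3ccccc3)c2O[C@@H]1c1ccc(OCc2ccccc2)c(OCc2ccccc2)c1 | intermediate
11 | (2R,3R)-7,8-bis(benzyloxy)-2-[3,4-bis(benzyloxy)phenyl]chroman-3-ol (2,3-cis) | O[C@@H]1Cc2ccc(OCc3ccccc3)c(OCc3ccccc3)c2O[C@@H]1c1ccc(OCc2ccccc2)c(OCc2ccccc2)c1 | intermediate
12 | (2R,3R)-7,8-bis(benzyloxy)-2-[3,4-bis(benzyloxy)phenyl]-3-(tert-butyldimethylsilyloxy)chroman | CC(C)(C)[Si](C)(C)O[C@@H]1Cc2ccc(OCc3ccccc3)c(OCc3ccccc3)c2O[C@@H]1c1ccc(OCc2ccccc2)c(OCc2ccccc2)c1 | intermediate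
13 | (2R,3R,4S)-7,8-bis(benzyloxy)-2-[3,4-bis(benzyloxy)phenyl]-3-(tert-butyldimethylsilyloxy)chroman-4-ol | CC(C)(C)[Si](C)(C)O[C@@H]1[C@@H](O)c2ccc(OCc3ccccc3)c(OCc3ccccc3)c2O[C@@H]1c1ccc(OCc2ccccc2)c(OCc2ccccc2)c1 | intermediate
14 | (2R,3S)-7,8-bis(benzyloxy)-2-[3,4-bis(benzyloxy)phenyl]-3-(tert-butyldimethylsilyloxy)chroman-4-one (2,3-cis) | CC(C)(C)[Si](C)(C)O[C@@H]1C(=O)c2ccc(OCc3ccccc3)c(OCc3ccccc3)c2O[C@@H]1c1ccc(OCc2ccccc2)c(OCc2ccccc2)c1 | intermediate
15 | (2R,3S,4S)-7,8-bis(benzyloxy)-2-[3,4-bis(benzyloxy)phenyl]-3,4-bis(tert-butyldimethylsilyloxy)chroman | CC(C)(C)[Si](C)(C)O[C@@H]1[C@@H](O[Si](C)(C)C(C)(C)C)c2ccc(OCc3ccccc3)c(OCc3ccccc3)c2O[C@@H]1c1ccc(OCc2ccccc2)c(OCc2ccccc2)c1 | intermediate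
16 | (2R,3S,4S)-7,8-bis(benzyloxy)-2-[3,4-bis(benzyloxy)phenyl]-6-bromo-3,4-bis(tert-butyldimethylsilyloxy)chroman | CC(C)(C)[Si](C)(C)O[C@@H]1[C@@H](O[Si](C)(C)C(C)(C)C)c2cc(Br)c(OCc3ccccc3)c(OCc3ccccc3)c2O[C@@H]1c1ccc(OCc2ccccc2)c(OCc2ccccc2)c1 | intermediate
17 | 6-lithio derivative of 15 (formed in the flask) | CC(C)(C)[Si](C)(C)O[C@@H]1[C@@H](O[Si](C)(C)C(C)(C)C)c2cc([Li])c(OCc3ccccc3)c(OCc3ccccc3)c2O[C@@H]1c1ccc(OCc2ccccc2)c(OCc2ccccc2)c1 | intermediate
18 | 6-(dichlorocerio) derivative of 15 (formed in the flask) | CC(C)(C)[Si](C)(C)O[C@@H]1[C@@H](O[Si](C)(C)C(C)(C)C)c2cc([Ce](Cl)Cl)c(OCc3ccccc3)c(OCc3ccccc3)c2O[C@@H]1c1ccc(OCc2ccccc2)c(OCc2ccccc2)c1 | intermediate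
19 | tertiary carbinol: 4-hydroxy-4-aryl adduct of 14 and 18, expected epimer with the new aryl group trans to the 3-silyloxy group (formed in the flask) | CC(C)(C)[Si](C)(C)O[C@@H]1[C@@](O)(c2cc3[C@H](O[Si](C)(C)C(C)(C)C)[C@@H](O[Si](C)(C)C(C)(C)C)[C@@H](c4ccc(OCc5ccccc5)c(OCc5ccccc5)c4)Oc3c(OCc3ccccc3)c2OCc2ccccc2)c2ccc(OCc3ccccc3)c(OCc3ccccc3)c2O[C@@H]1c1ccc(OCc2ccccc2)c(OCc2ccccc2)c1 | intermediate
20 | (2R)-3-(tert-butyldimethylsilyloxy)-4-aryl-2H-chromene dimer (C3=C4 silyl enol ether; aryl = lower unit of 15 bound through C6) | CC(C)(C)[Si](C)(C)OC1=C(c2cc3[C@H](O[Si](C)(C)C(C)(C)C)[C@@H](O[Si](C)(C)C(C)(C)C)[C@@H](c4ccc(OCc5ccccc5)c(OCc5ccccc5)c4)Oc3c(OCc3ccccc3)c2OCc2ccccc2)c2ccc(OCc3ccccc3)c(OCc3ccccc3)c2O[C@@H]1c1ccc(OCc2ccccc2)c(OCc2ccccc2)c1 | intermediate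
21 | all-cis protected dimer (upper unit 2α-aryl, 3α-silyloxy, 4α-aryl; lower unit 2α-aryl, 3α-silyloxy, 4β-silyloxy; eight benzyl ethers) | CC(C)(C)[Si](C)(C)O[C@@H]1[C@H](c2cc3[C@H](O[Si](C)(C)C(C)(C)C)[C@@H](O[Si](C)(C)C(C)(C)C)[C@@H](c4ccc(OCc5ccccc5)c(OCc5ccccc5)c4)Oc3c(OCc3ccccc3)c2OCc2ccccc2)c2ccc(OCc3ccccc3)c(OCc3ccccc3)c2O[C@@H]1c1ccc(OCc2ccccc2)c(OCc2ccccc2)c1 | intermediate
22 | octaphenol tris(tert-butyldimethylsilyl) ether of the target (silyl ethers at C3 of the upper unit and at C3 and C4 of the lower unit) | CC(C)(C)[Si](C)(C)O[C@@H]1[C@H](c2cc3[C@H](O[Si](C)(C)C(C)(C)C)[C@@H](O[Si](C)(C)C(C)(C)C)[C@@H](c4ccc(O)c(O)c4)Oc3c(O)c2O)c2ccc(O)c(O)c2O[C@@H]1c1ccc(O)c(O)c1 | intermediate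
23 | (2R,3R,4R)-2-(3,4-dihydroxyphenyl)-4-[(2R,3R,4S)-2-(3,4-dihydroxyphenyl)-3,4,7,8-tetrahydroxychroman-6-yl]chroman-3,7,8-triol | Oc1ccc([C@H]2Oc3c(ccc(O)c3O)[C@@H](c3cc4c(c(O)c3O)O[C@H](c3ccc(O)c(O)c3)[C@H](O)[C@H]4O)[C@H]2O)cc1O | target

**Step count and risks**

Total step count: 17. Longest linear sequence: 16 steps (steps 1–10, 12–17).

Steps most likely to fail:

1. Step 5 (proposed new method). What may go wrong: over-alkylation of the enolate (bis-benzylation), competing O-benzylation, or stalling of the copper-mediated ring closure in the strongly basic medium. The fallback uses three known reactions. Aldehyde 3 and ketone 6 are condensed (NaOH, EtOH/THF, Claisen–Schmidt condensation) to the chalcone (E)-3-[3,4-bis(benzyloxy)-2-bromophenyl]-1-[3,4-bis(benzyloxy)phenyl]prop-2-en-1-one F1. Its C=C bond is reduced by conjugate hydride transfer ([(Ph3P)CuH]6 as catalyst, polymethylhydrosiloxane, toluene), which spares the aryl bromide and gives ketone 7 as an isolated compound. Ketone 7 is cyclised by the known copper-catalysed intramolecular enolate O-arylation (CuI, 1,10-phenanthroline, K3PO4, DMF, 110 °C). The fallback sets out from 3 (with 6) and comes back to the route at 8.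

2. Step 6. What may go wrong: insufficient discrimination of the two alkene faces by the bulky borane, or sluggish addition to the hindered enol ether. The fallback replaces reagent control by resolution. Chromene 8 is hydroborated with BH3·SMe2 (THF, 0 °C; then NaOH, H2O2) to the racemic 2,3-trans-7,8-bis(benzyloxy)-2-[3,4-bis(benzyloxy)phenyl]chroman-3-ol F2. This is esterified with (S)-2-methoxy-2-phenylacetic acid (DCC, DMAP, CH2Cl2) to the (S)-2-methoxy-2-phenylacetate of the (2R,3S)-alcohol F3 and the (S)-2-methoxy-2-phenylacetate of the (2S,3R)-alcohol F4, which are separated by chromatography or crystallisation. Saponification of F3 (LiOH, THF/H2O) gives the enantiopure alcohol. The fallback sets out from 8 and comes back to the route at 9.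

3. Step 15. What may go wrong: failure of the hindered tetrasubstituted silyl enol ether to take up hydrogen, poor facial selectivity, or partial loss of benzyl ethers before the alkene is reduced. The fallback sets C4 and C3 in two separate polar steps. The silyl enol ether of 20 is cleaved selectively (Bu4NF buffered with AcOH, THF, −78 °C); protonation at C4 on the face opposite the C2 aryl group should give the (2R,4S)-2,4-cis-4-arylflavan-3-one F5 with the benzyl and alkyl silyl ethers intact. Reduction with Li[HB(s-Bu)3] (THF, −78 °C, equatorial hydride attack) should give the all-cis alcohol with a free 3-OH in the upper unit, F6. Hydrogenolysis (H2, Pd(OH)2/C, THF/EtOAc) gives the octaphenol bis(silyl ether) F7, which is desilylated with HF·pyridine. The fallback sets out from 20 and comes back to the route at 23.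

**Further compounds**

F1 | step 5 | (E)-3-[3,4-bis(benzyloxy)-2-bromophenyl]-1-[3,4-bis(benzyloxy)phenyl]prop-2-en-1-one | O=C(/C=C/c1ccc(OCc2ccccc2)c(OCc2ccccc2)c1Br)c1ccc(OCc2ccccc2)c(OCc2ccccc2)c1
F2 | step 6 | racemic 2,3-trans-7,8-bis(benzyloxy)-2-[3,4-bis(benzyloxy)phenyl]chroman-3-ol (both enantiomers written) | O[C@H]1Cc2ccc(OCc3ccccc3)c(OCc3ccccc3)c2O[C@@H]1c1ccc(OCc2ccccc2)c(OCc2ccccc2)c1.O[C@@H]1Cc2ccc(OCc3ccccc3)c(OCc3ccccc3)c2O[C@H]1c1ccc(OCc2ccccc2)c(OCc2ccccc2)c1
F3 | step 6 | (2R,3S)-7,8-bis(benzyloxy)-2-[3,4-bis(benzyloxy)phenyl]chroman-3-yl (S)-2-methoxy-2-phenylacetate | CO[C@H](C(=O)O[C@H]1Cc2ccc(OCc3ccccc3)c(OCc3ccccc3)c2O[C@@H]1c1ccc(OCc2ccccc2)c(OCc2ccccc2)c1)c1ccccc1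
F4 | step 6 | (2S,3R)-7,8-bis(benzyloxy)-2-[3,4-bis(benzyloxy)phenyl]chroman-3-yl (S)-2-methoxy-2-phenylacetate | CO[C@H](C(=O)O[C@@H]1Cc2ccc(OCc3ccccc3)c(OCc3ccccc3)c2O[C@H]1c1ccc(OCc2ccccc2)c(OCc2ccccc2)c1)c1ccccc1
F5 | step 15 | (2R,4S)-2,4-cis-4-arylflavan-3-one dimer (eight benzyl ethers, lower unit 3,4-bis(silyl ether)) | O=C1[C@H](c2cc3[C@H](O[Si](C)(C)C(C)(C)C)[C@@H](O[Si](C)(C)C(C)(C)C)[C@@H](c4ccc(OCc5ccccc5)c(OCc5ccccc5)c4)Oc3c(OCc3ccccc3)c2OCc2ccccc2)c2ccc(OCc3ccccc3)c(OCc3ccccc3)c2O[C@@H]1c1ccc(OCc2ccccc2)c(OCc2ccccc2)c1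
F6 | step 15 | all-cis dimer with free 3-OH in the upper unit (eight benzyl ethers, lower unit 3,4-bis(silyl ether)) | O[C@@H]1[C@H](c2cc3[C@H](O[Si](C)(C)C(C)(C)C)[C@@H](O[Si](C)(C)C(C)(C)C)[C@@H](c4ccc(OCc5ccccc5)c(OCc5ccccc5)c4)Oc3c(OCc3ccccc3)c2OCc2ccccc2)c2ccc(OCc3ccccc3)c(OCc3ccccc3)c2O[C@@H]1c1ccc(OCc2ccccc2)c(OCc2ccccc2)c1
F7 | step 15 | octaphenol with free 3-OH in the upper unit and 3,4-bis(tert-butyldimethylsilyl ether) in the lower unit | O[C@@H]1[C@H](c2cc3[C@H](O[Si](C)(C)C(C)(C)C)[C@@H](O[Si](C)(C)C(C)(C)C)[C@@H](c4ccc(O)c(O)c4)Oc3c(O)c2O)c2ccc(O)c(O)c2O[C@@H]1c1ccc(O)c(O)c1
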